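The locants follow 2H-chromene numbering: O1, C2, C3, C4, C4a, C5 to C8, C8a. C1' is the ring-B carbon and C1'' is the prenyl CH2.

- **Cuts, in retrosynthetic order:** the O–Si bond on ring B; the ring-B-side C=O back to CH2; the CH2–C1' bond to ring B; then in one stroke O1–C2 and C4–C4a of the pyran together with C8–C1'' of the prenyl group; last, the two tertiary alkyl–O bonds on O1 and O7.
- **Forward order:** both benzene rings are bought. The ring-A acetophenone receives a 1,1-dimethylpropargyl group on its para-OH (later O1) and a 1,1-dimethylallyl group on its chelated ortho-OH (later O7). One heating programme moves both C5 units from O to C and closes the pyran, the only ring made and hence the last. Ring B is then joined by enolate arylation, the CH2 is oxidised to the second C=O, and the silyl group is removed.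
- **Feature that allows the event:** ring A is an acylphloroglucinol (O1, O5, O7 on alternate carbons, acyl on C6), so the precursor carries H only on C8 and C4a. C8 is the single open ortho carbon of O7, and C4a is the single open ortho carbon of O1 once C8 is filled. C2 of the pyran and the end carbon of the prenyl group are both CMe2, the carbinol carbons of two tertiary, [3,3]-active aryl ethers.
- **Stereochemistry:** none has to be set. There is no stereocentre, and the ring alkene C3=C4 is cis by ring size.

Key step: step 4

Remark: the target has no stereocentre and no configurationally free double bond, so it is achiral and the given SMILES defines it fully; compounds 1, 2, 4 and 12 are taken as catalogue chemicals.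

Step 1
Reactants: 1 1-(2,4-dihydroxy-6-methoxyphenyl)ethanone; 2 3-chloro-3-methylbut-1-yne
Product: 3 1-[2-hydroxy-6-methoxy-4-(2-methylbut-3-yn-2-yloxy)phenyl]ethanone
Conditions: K2CO3, KI (cat.), CuI (cat.), acetone, 55 °C
Reagents that add atoms: none
Why: Copper-catalysed O-propargylation of a phenol with a tertiary propargylic chloride should take only the para-OH, which is free and the more acidic, because the ortho-OH is held by a hydrogen bond to the acetyl C=O; no stereocentre is formed.

Step 2
Reactants: 4 2-methylbut-3-en-2-ol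
Product: 6 methyl 2-methylbut-3-en-2-yl carbonate, via lithium alkoxide 5 (not isolated)
Conditions: n-BuLi, THF, -78 °C; then ClCO2Me, -78 °C to rt
Reagents that add atoms: methyl chloroformate, COC(=O)Cl
Why: Acylation of the lithium alkoxide of a tertiary allylic alcohol with a chloroformate is a standard carbonate synthesis and supplies the ionisable partner for step 3; no stereocentre is formed.

Step 3
Reactants: 3 1-[2-hydroxy-6-methoxy-4-(2-methylbut-3-yn-2-yloxy)phenyl]ethanone; 6 methyl 2-methylbut-3-en-2-yl carbonate
Product: 7 1-[2-methoxy-6-(2-methylbut-3-en-2-yloxy)-4-(2-methylbut-3-yn-2-yloxy)phenyl]ethanone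
Conditions: Pd(PPh3)4 (5 mol %), THF, 0 °C to rt, Ar; chromatography on Et3N-washed silica
Reagents that add atoms: none
Why: In this Tsuji–Trost O-allylation under neutral conditions Pd(0) ionises 6 with loss of CO2, the liberated methoxide deprotonates the chelated phenol, and the phenoxide should attack the 1,1-dimethyl-π-allyl complex at its more substituted end under kinetic control (the known reverse prenylation of phenols), while the aryl propargyl ether and the terminal alkyne are not ionised at this temperature; no stereocentre is formed.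

Step 4
Reactants: 7 1-[2-methoxy-6-(2-methylbut-3-en-2-yloxy)-4-(2-methylbut-3-yn-2-yloxy)phenyl]ethanone
Product: 11 1-[7-hydroxy-5-methoxy-2,2-dimethyl-8-(3-methylbut-2-enyl)-2H-chromen-6-yl]ethanone, via prenylphenol propargyl ether 8 (not isolated), via ortho-allenylphenol 9 (not isolated), via ortho-quinone methide 10 (not isolated)
Conditions: PhNEt2 (degassed), Ar, 110 °C, then 170 °C in the same flask
Reagents that add atoms: none
Why: At about 110 °C the aryl 1,1-dimethylallyl ether on O7 should undergo an aromatic Claisen rearrangement ([3,3] shift through a chair, then enolisation) to C8, which forms the C8–CH2 bond, turns the reverse-prenyl ether into a normal prenyl group and frees the chelated O7–H (8). At about 170 °C the aryl 1,1-dimethylpropargyl ether on O1 should follow with a propargyl Claisen rearrangement to C4a (C4–C4a formed, O1–C2 broken) to give ortho-allenylphenol 9, and a [1,5]-H shift from O1–H to the central allene carbon C3 then gives the (Z)-ortho-quinone methide 10. The pyran is closed by a thermal disrotatory oxa-6π electrocyclisation of the 1-oxatriene O1=C8a–C4a=C4–C3=C2, which re-forms O1–C2 and restores the aromaticity of ring A. The closest known reaction types are the Claisen rearrangement of aryl 1,1-dimethylallyl ethers to ortho-prenylphenols and the thermal conversion of aryl 1,1-dimethylpropargyl ethers into 2,2-dimethyl-2H-chromenes, here run one after the other in one flask. No stereocentre is formed, and the C3=C4 double bond can only be cis inside the six-membered ring. The step needs site selectivity (prenyl to C8, pyran carbon to C4a), and the substrate secures it: O7 has C8 as its only H-bearing ortho carbon because C6 carries the acetyl group, tertiary allyl ethers rearrange at clearly lower temperature than tertiary propargyl ethers so that C8 is filled first, C4a is then the only open ortho carbon of O1 with O1 the only unalkylated oxygen next to it (O5 is methylated), and the basic solvent holds back acid-induced loss of the tertiary groups.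

Step 5
Reactants: 11 1-[7-hydroxy-5-methoxy-2,2-dimethyl-8-(3-methylbut-2-enyl)-2H-chromen-6-yl]ethanone; 12 (4-bromophenoxy)triisopropylsilane
Product: 13 1-[7-hydroxy-5-methoxy-2,2-dimethyl-8-(3-methylbut-2-enyl)-2H-chromen-6-yl]-2-[4-(triisopropylsilyloxy)phenyl]ethanone
Conditions: Pd2(dba)3 (2.5 mol %), XPhos (6 mol %), NaOt-Bu (3 equiv), toluene, 80 °C, Ar
Reagents that add atoms: none
Why: In this Pd-catalysed α-arylation of an aryl methyl ketone (Buchwald–Hartwig type) the excess base makes the phenoxide-enolate, whose unhindered CH2 end binds to ArPdBr and couples by reductive elimination, the more hindered product enolate should resist a second arylation, and the flanked phenoxide and the substituted alkenes are poor competitors; no stereocentre is formed.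

Step 6
Reactants: 13 1-[7-hydroxy-5-methoxy-2,2-dimethyl-8-(3-methylbut-2-enyl)-2H-chromen-6-yl]-2-[4-(triisopropylsilyloxy)phenyl]ethanone
Product: 15 1-[7-hydroxy-5-methoxy-2,2-dimethyl-8-(3-methylbut-2-enyl)-2H-chromen-6-yl]-2-[4-(triisopropylsilyloxy)phenyl]ethane-1,2-dione, via alpha-hydroperoxy ketone 14 (not isolated)
Conditions: DABCO, air, DMF, 90 °C, dark
Reagents that add atoms: dioxygen, O=O
Why: In this amine-promoted aerobic oxidation of a deoxybenzoin to a benzil the doubly activated CH2 enolises, takes up O2 to give hydroperoxide 14 and loses water (Kornblum–DeLaMare-type) to the 1,2-diketone, while the prenyl and chromene alkenes should not react with ground-state oxygen in the dark; the transient stereocentre of 14 is destroyed.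

Step 7
Reactants: 15 1-[7-hydroxy-5-methoxy-2,2-dimethyl-8-(3-methylbut-2-enyl)-2H-chromen-6-yl]-2-[4-(triisopropylsilyloxy)phenyl]ethane-1,2-dione
Product: 16 derrisdione A, 1-[7-hydroxy-5-methoxy-2,2-dimethyl-8-(3-methylbut-2-enyl)-2H-chromen-6-yl]-2-(4-hydroxyphenyl)ethane-1,2-dione
Conditions: TBAF, AcOH, THF, 0 °C
Reagents that add atoms: none
Why: Fluoride-induced cleavage of the aryl silyl ether, buffered with acetic acid so that neither a benzilic acid rearrangement nor an acid cyclisation of the ortho-prenylphenol can set in, should free the ring-B phenol and give the target.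

Compound list
1 | 1-(2,4-dihydroxy-6-methoxyphenyl)ethanone | CC(=O)c1c(O)cc(O)cc1OC | starting material
2 | 3-chloro-3-methylbut-1-yne | CC(C)(Cl)C#C | starting material
3 | 1-[2-hydroxy-6-methoxy-4-(2-methylbut-3-yn-2-yloxy)phenyl]ethanone | CC(=O)c1c(O)cc(OC(C)(C)C#C)cc1OC | intermediate
4 | 2-methylbut-3-en-2-ol | CC(C)(O)C=C | starting material
5 | lithium 2-methylbut-3-en-2-olate (not isolated) | [Li+].[O-]C(C)(C)C=C | intermediate
6 | methyl 2-methylbut-3-en-2-yl carbonate | COC(=O)OC(C)(C)C=C | intermediate
7 | 1-[2-methoxy-6-(2-methylbut-3-en-2-yloxy)-4-(2-methylbut-3-yn-2-yloxy)phenyl]ethanone | CC(=O)c1c(OC(C)(C)C=C)cc(OC(C)(C)C#C)cc1OC | intermediate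
8 | 1-[2-hydroxy-6-methoxy-3-(3-methylbut-2-enyl)-4-(2-methylbut-3-yn-2-yloxy)phenyl]ethanone (not isolated) | CC(=O)c1c(O)c(CC=C(C)C)c(OC(C)(C)C#C)cc1OC | intermediate
9 | 1-[2,4-dihydroxy-6-methoxy-5-(3-methylbuta-1,2-dienyl)-3-(3-methylbut-2-enyl)phenyl]ethanone (not isolated) | CC(=O)c1c(O)c(CC=C(C)C)c(O)c(C=C=C(C)C)c1OC | intermediate
10 | (6Z)-4-acetyl-3-hydroxy-5-methoxy-2-(3-methylbut-2-enyl)-6-(3-methylbut-2-enylidene)cyclohexa-2,4-dien-1-one (not isolated) | CC(=O)C1=C(OC)/C(=C/C=C(C)C)C(=O)C(CC=C(C)C)=C1O | intermediate
11 | 1-[7-hydroxy-5-methoxy-2,2-dimethyl-8-(3-methylbut-2-enyl)-2H-chromen-6-yl]ethanone | CC(=O)c1c(O)c(CC=C(C)C)c2OC(C)(C)C=Cc2c1OC | intermediate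
12 | (4-bromophenoxy)triisopropylsilane | CC(C)[Si](Oc1ccc(Br)cc1)(C(C)C)C(C)C | starting material
13 | 1-[7-hydroxy-5-methoxy-2,2-dimethyl-8-(3-methylbut-2-enyl)-2H-chromen-6-yl]-2-[4-(triisopropylsilyloxy)phenyl]ethanone | COc1c2c(c(CC=C(C)C)c(O)c1C(=O)Cc1ccc(O[Si](C(C)C)(C(C)C)C(C)C)cc1)OC(C)(C)C=C2 | intermediate
14 | racemic 2-hydroperoxy-1-[7-hydroxy-5-methoxy-2,2-dimethyl-8-(3-methylbut-2-enyl)-2H-chromen-6-yl]-2-[4-(triisopropylsilyloxy)phenyl]ethanone (not isolated) | COc1c2c(c(CC=C(C)C)c(O)c1C(=O)C(OO)c1ccc(O[Si](C(C)C)(C(C)C)C(C)C)cc1)OC(C)(C)C=C2 | intermediate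
15 | 1-[7-hydroxy-5-methoxy-2,2-dimethyl-8-(3-methylbut-2-enyl)-2H-chromen-6-yl]-2-[4-(triisopropylsilyloxy)phenyl]ethane-1,2-dione | COc1c2c(c(CC=C(C)C)c(O)c1C(=O)C(=O)c1ccc(O[Si](C(C)C)(C(C)C)C(C)C)cc1)OC(C)(C)C=C2 | intermediate
16 | derrisdione A | COc1c2c(c(CC=C(C)C)c(O)c1C(=O)C(=O)c1ccc(O)cc1)OC(C)(C)C=C2 | target

Total step count: 7. Longest linear sequence: 6 (steps 1, 3, 4, 5, 6, 7, from compound 1).

Steps most likely to fail

Step 3. The hydrogen-bonded, acyl-stabilised phenoxide may alkylate slowly. The tertiary aryl ether may also be re-ionised by Pd(0), so that the allyl group drifts to the linear O-prenyl position or to carbon. The fallback builds the tertiary ether without a π-allyl intermediate. It sets out from 3, which is O-alkylated with 2-bromo-2-methylpropanal (K2CO3, DMF, rt) to give 2-[2-acetyl-3-methoxy-5-(2-methylbut-3-yn-2-yloxy)phenoxy]-2-methylpropanal F1. A Wittig methylenation (Ph3P=CH2, THF, -78 to 0 °C) should be selective for the aldehyde over the di-ortho-substituted aryl ketone. It turns the formyl group into the vinyl group and comes back to the route at 7.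

Step 5. Enolisation of a ketone that already carries a phenoxide may stay incomplete. The chelating phenoxide-enolate may also tie up palladium, so that the coupling stalls. The fallback removes the acidic site before the C–C bond is made. It sets out from 11, which is converted (NaH, MOMCl, DMF, 0 °C) into 1-[5-methoxy-7-(methoxymethoxy)-2,2-dimethyl-8-(3-methylbut-2-enyl)-2H-chromen-6-yl]ethanone F2. This is arylated with 12 under the catalysis of step 5 to give 1-[5-methoxy-7-(methoxymethoxy)-2,2-dimethyl-8-(3-methylbut-2-enyl)-2H-chromen-6-yl]-2-[4-(triisopropylsilyloxy)phenyl]ethanone F3. Catalytic HCl in MeOH at rt removes the acetal ortho to the carbonyl group while the aryl silyl ether stays. The sequence comes back to the route at 13.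

Step 6. The hydroperoxide may fragment with C–C cleavage instead of losing water. Slow allylic autoxidation of the prenyl group may also accompany a sluggish oxidation of the phenoxide-bearing ketone. The fallback separates oxygen transfer from dehydrogenation. It sets out from 13, whose dianion (KHMDS, 2.2 equiv, THF, -78 °C) is hydroxylated with 3-phenyl-2-(phenylsulfonyl)oxaziridine (Davis oxidation). This gives racemic 2-hydroxy-1-[7-hydroxy-5-methoxy-2,2-dimethyl-8-(3-methylbut-2-enyl)-2H-chromen-6-yl]-2-[4-(triisopropylsilyloxy)phenyl]ethanone F4. Oxidation of this benzoin with MnO2 (CH2Cl2, rt) comes back to the route at 15.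

Further compounds
F1 | step 3 | 2-[2-acetyl-3-methoxy-5-(2-methylbut-3-yn-2-yloxy)phenoxy]-2-methylpropanal | CC(=O)c1c(OC)cc(OC(C)(C)C#C)cc1OC(C)(C)C=O
F2 | step 5 | 1-[5-methoxy-7-(methoxymethoxy)-2,2-dimethyl-8-(3-methylbut-2-enyl)-2H-chromen-6-yl]ethanone | CC(=O)c1c(OCOC)c(CC=C(C)C)c2OC(C)(C)C=Cc2c1OC
F3 | step 5 | 1-[5-methoxy-7-(methoxymethoxy)-2,2-dimethyl-8-(3-methylbut-2-enyl)-2H-chromen-6-yl]-2-[4-(triisopropylsilyloxy)phenyl]ethanone | COCOc1c(CC=C(C)C)c2OC(C)(C)C=Cc2c(OC)c1C(=O)Cc1ccc(O[Si](C(C)C)(C(C)C)C(C)C)cc1
F4 | step 6 | racemic 2-hydroxy-1-[7-hydroxy-5-methoxy-2,2-dimethyl-8-(3-methylbut-2-enyl)-2H-chromen-6-yl]-2-[4-(triisopropylsilyloxy)phenyl]ethanone | COc1c2c(c(CC=C(C)C)c(O)c1C(=O)C(O)c1ccc(O[Si](C(C)C)(C(C)C)C(C)C)cc1)OC(C)(C)C=C2
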